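**Plan**
- Retrosynthesis: the C2–Br and C3–Br bonds are cut first (late electrophilic bromination of the free indole) and N1 is masked as its phenylsulfonyl derivative. The benzo ring is then opened at C5–C6 with formal return of HBr, which gives a 3-(1-bromovinyl)-2-(2,2-dibromovinyl)pyrrole.
- Enabling feature: the carbocycle C3a–C4–C5–C6–C7–C7a is fused to a pyrrole whose C2=C3 bond (C7a=C3a of the indole) can act as the central alkene of a triene. The bromines sit on C4 (the alkene carbon bonded to C3a) and on C6 (a triene terminus), so a CBr2 terminus supplies both the C6 bromine and the leaving group for aromatization.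
- The triene is cut further at C6=C7 (dibromo-olefination with CBr4), at C7–C7a (formylation with DMF) and at C4–Br (from the acetyl C=O of 3-acetyl-1-(phenylsulfonyl)pyrrole).
- Forward: the pyrrole ring is bought; C7 and then C6 are attached at pyrrole C2, the acetyl group becomes the bromoalkene, and the benzene ring closes as the only ring-forming event. Desulfonylation and bromination of C3 and C2 finish the target.
- Stereochemistry: the target is planar and achiral, with no stereocentre and no stereogenic alkene. The two sp3 carbons of the transient dihydroindole carry identical substituent pairs, so nothing has to be controlled.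

Key step: step 6

Assumption: the three starting materials and all reagents are purchased, and LiN(iPr)2 is used as a commercial solution.

Step 1
Reactants: 1 3-acetyl-1-(phenylsulfonyl)-1H-pyrrole
Product: 2 2-methyl-2-[1-(phenylsulfonyl)-1H-pyrrol-3-yl]-1,3-dioxolane
Conditions: HOCH2CH2OH (5 equiv), TsOH·H2O (cat.), toluene, reflux, Dean–Stark
Reagents that add atoms: ethylene glycol, OCCO
Why: Acid-catalysed ketalization with azeotropic removal of water should mask the enolizable acetyl group before the strong base of step 2 and turn it into a lithium-coordinating group, the N-sulfonylpyrrole being stable to catalytic TsOH.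

Step 2
Reactants: 2 2-methyl-2-[1-(phenylsulfonyl)-1H-pyrrol-3-yl]-1,3-dioxolane; 3 N,N-dimethylformamide
Product: 6 3-(2-methyl-1,3-dioxolan-2-yl)-1-(phenylsulfonyl)-1H-pyrrole-2-carbaldehyde, via 2-lithiopyrrole 4 (not isolated), via lithium aminoalkoxide adduct 5 (not isolated)
Conditions: LiN(iPr)2 (1.2 equiv), THF, −78 °C; then DMF (3 equiv), −78 → 0 °C; sat. aq. NH4Cl
Reagents that add atoms: N,N-dimethylformamide (3), CN(C)C=O
Why: Directed ortho-metalation should fall on C2, the α-position acidified by the sulfonyl group and held by chelation to a dioxolane oxygen, and the aryllithium is then formylated by DMF (Bouveault aldehyde synthesis), the adduct collapsing to the aldehyde on buffered work-up.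

Step 3
Reactants: 6 3-(2-methyl-1,3-dioxolan-2-yl)-1-(phenylsulfonyl)-1H-pyrrole-2-carbaldehyde; 7 carbon tetrabromide
Product: 8 2-[2-(2,2-dibromoethenyl)-1-(phenylsulfonyl)-1H-pyrrol-3-yl]-2-methyl-1,3-dioxolane
Conditions: CBr4 (2 equiv), PPh3 (4 equiv), Et3N (1 equiv), CH2Cl2, 0 °C
Reagents that add atoms: carbon tetrabromide (7), BrC(Br)(Br)Br
Why: Ramirez dibromo-olefination (first stage of the Corey–Fuchs sequence), in which the ylide Ph3P=CBr2 formed in the flask undergoes a Wittig reaction with the aldehyde, should install C6 with both bromines while Et3N buffers the medium so that the ketal is kept.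

Step 4
Reactants: 8 2-[2-(2,2-dibromoethenyl)-1-(phenylsulfonyl)-1H-pyrrol-3-yl]-2-methyl-1,3-dioxolane
Product: 9 1-[2-(2,2-dibromoethenyl)-1-(phenylsulfonyl)-1H-pyrrol-3-yl]ethan-1-one
Conditions: 1 M aq. HCl, THF, rt
Reagents that add atoms: water, O
Why: Acid-catalysed ketal hydrolysis should free the methyl ketone, since neither the gem-dibromoalkene nor the N-sulfonyl group reacts with dilute aqueous acid at room temperature.

Step 5
Reactants: 9 1-[2-(2,2-dibromoethenyl)-1-(phenylsulfonyl)-1H-pyrrol-3-yl]ethan-1-one
Product: 10 3-(1-bromoethenyl)-2-(2,2-dibromoethenyl)-1-(phenylsulfonyl)-1H-pyrrole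
Conditions: P(OPh)3, Br2, CH2Cl2, −60 °C; then Et3N and 9, −60 °C → rt, then 40 °C
Reagents that add atoms: bromine, BrBr
Why: Deoxybromination of an enolizable methyl ketone with preformed triphenyl phosphite dibromide (oxyphosphonium activation of the carbonyl, bromide delivery, loss of HBr toward the only enolizable side) should give the 1-bromovinyl group, driven by P=O formation and with no free Br2 left to attack the pyrrole or the dibromoalkene.

Step 6
Reactants: 10 3-(1-bromoethenyl)-2-(2,2-dibromoethenyl)-1-(phenylsulfonyl)-1H-pyrrole
Product: 12 4,6-dibromo-1-(phenylsulfonyl)-1H-indole, via dihydroindole 11 (not isolated)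
Conditions: 1,2-dichlorobenzene (0.02 M, degassed), propylene oxide (5 equiv), BHT (cat.), sealed tube, 180 °C, dark
Reagents that add atoms: none
Why: On heating, the cis-fixed triene C5=C4–C3a=C7a–C7=C6 of 10, whose central alkene is the pyrrole C2=C3 bond, should undergo a thermal six-electron electrocyclization that joins the CH2 terminus (C5) to the CBr2 terminus (C6) and gives dihydroindole 11, which then loses HBr across C5–C6 (a C5 hydrogen and one C6 bromine) to aromatize both rings. The closest known reaction type is the thermal 6π-electrocyclization and eliminative aromatization of 2,3-dialkenylpyrroles and 2,3-dialkenylindoles to indoles and carbazoles, applied here to a triene with a gem-dibromo terminus, a substitution pattern whose inward bromine is expected to slow the closure and is the reason for the high temperature. The six-membered carbocycle closes in the disrotatory mode allowed for a ground-state 4n+2 system, by bonding the two termini of the triene. No stereocentre results, because C5 and C6 of 11 each carry two identical substituents and both become sp2 on aromatization. The step needs aromatization by elimination and not by dehydrogenation so that exactly one bromine stays at C6; the CBr2 group secures this because the only sp3 C–H next to C6 in 11 is on C5, so every loss of HBr ends in the 4,6-dibromo arene, while the C4 bromine is vinylic throughout and cannot be expelled. The N-phenylsulfonyl group lowers the aromatic stabilization that the pyrrole gives up in 11, the irreversible HBr loss drains the unfavourable equilibrium, and propylene oxide traps HBr without being basic enough to turn the bromoalkenes into alkynes.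

Step 7
Reactants: 12 4,6-dibromo-1-(phenylsulfonyl)-1H-indole
Product: 13 4,6-dibromo-1H-indole
Conditions: 2 M aq. NaOH, MeOH/THF, 65 °C
Reagents that add atoms: none
Why: Base-mediated N-desulfonylation (attack of hydroxide or methoxide at sulfur with the dibromoindolide as leaving group) should free N–H, aryl bromides being inert to these conditions.

Step 8
Reactants: 13 4,6-dibromo-1H-indole
Product: 15 2,3,4,6-tetrabromo-1H-indole, via tribromoindole 14 (not isolated)
Conditions: NBS (2.05 equiv in two portions), THF, −78 °C → rt, dark, N2
Reagents that add atoms: N-bromosuccinimide, O=C1CCC(=O)N1Br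
Why: Electrophilic aromatic bromination of the indole enamine should take C3 first and then C2, the only other pyrrole-ring position, because the benzo ring is deactivated by its two bromines.

**Compound list**
1 | 3-acetyl-1-(phenylsulfonyl)-1H-pyrrole | CC(=O)c1ccn(c1)S(=O)(=O)c1ccccc1 | starting material
2 | 2-methyl-2-[1-(phenylsulfonyl)-1H-pyrrol-3-yl]-1,3-dioxolane | CC1(OCCO1)c1ccn(c1)S(=O)(=O)c1ccccc1 | intermediate
3 | N,N-dimethylformamide | CN(C)C=O | starting material
4 | 2-lithio-3-(2-methyl-1,3-dioxolan-2-yl)-1-(phenylsulfonyl)pyrrole (not isolated) | [Li]c1c(C2(C)OCCO2)ccn1S(=O)(=O)c1ccccc1 | intermediate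
5 | lithium (dimethylamino)[3-(2-methyl-1,3-dioxolan-2-yl)-1-(phenylsulfonyl)pyrrol-2-yl]methoxide, racemic (not isolated) | [Li]OC(N(C)C)c1c(C2(C)OCCO2)ccn1S(=O)(=O)c1ccccc1 | intermediate
6 | 3-(2-methyl-1,3-dioxolan-2-yl)-1-(phenylsulfonyl)-1H-pyrrole-2-carbaldehyde | O=Cc1c(C2(C)OCCO2)ccn1S(=O)(=O)c1ccccc1 | intermediate
7 | carbon tetrabromide | BrC(Br)(Br)Br | starting material
8 | 2-[2-(2,2-dibromoethenyl)-1-(phenylsulfonyl)-1H-pyrrol-3-yl]-2-methyl-1,3-dioxolane | BrC(Br)=Cc1c(C2(C)OCCO2)ccn1S(=O)(=O)c1ccccc1 | intermediate
9 | 1-[2-(2,2-dibromoethenyl)-1-(phenylsulfonyl)-1H-pyrrol-3-yl]ethan-1-one | CC(=O)c1ccn(S(=O)(=O)c2ccccc2)c1C=C(Br)Br | intermediate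
10 | 3-(1-bromoethenyl)-2-(2,2-dibromoethenyl)-1-(phenylsulfonyl)-1H-pyrrole | C=C(Br)c1ccn(S(=O)(=O)c2ccccc2)c1C=C(Br)Br | intermediate
11 | 4,6,6-tribromo-1-(phenylsulfonyl)-5,6-dihydro-1H-indole (not isolated) | O=S(=O)(c1ccccc1)N1C=CC2=C(Br)CC(Br)(Br)C=C12 | intermediate
12 | 4,6-dibromo-1-(phenylsulfonyl)-1H-indole | O=S(=O)(c1ccccc1)n1ccc2c(Br)cc(Br)cc21 | intermediate
13 | 4,6-dibromo-1H-indole | Brc1cc(Br)c2cc[nH]c2c1 | intermediate
14 | 3,4,6-tribromo-1H-indole (not isolated) | Brc1cc(Br)c2c(Br)c[nH]c2c1 | intermediate
15 | 2,3,4,6-tetrabromo-1H-indole | Brc1cc(Br)c2c(Br)c(Br)[nH]c2c1 | target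

**Total step count:** 8
**Longest linear sequence:** 8 steps (1 → 15)

**Steps most likely to fail**

1. Step 6. The disrotatory closure, slowed by the inward bromine and by the partial loss of pyrrole aromaticity, may be outrun by thermal polymerization or dehydrobromination of the bromodiene. The fallback sets out from 10 and comes back at 12, and replaces ground-state activation by excited-state activation. Triene 10 would be irradiated at room temperature (medium-pressure Hg lamp, Pyrex filter, degassed benzene, propylene oxide), so that a conrotatory 6π-photocyclization of the Mallory type, in its non-oxidative eliminative form, leads to the same dihydroindole 11. This would lose HBr in the dark to give 12. The detour makes no compound outside the list (entry F0).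

2. Step 8. The second bromination may run on into the benzo ring, or the electron-rich dibromoindole may be oxidized at C2 before it can be isolated. The fallback sets out from 13 and comes back at 15, and introduces the C2 bromine from a lactam carbonyl instead of by electrophilic substitution. Indole 13 would be treated with pyridinium tribromide in t-BuOH/H2O to give 3,3,4,6-tetrabromoindolin-2-one F1. Zn in AcOH would then remove the C3 bromines to give 4,6-dibromoindolin-2-one F2. POBr3 and imidazole in 1,2-dichloroethane at 80 °C would convert the lactam to 2,4,6-tribromo-1H-indole F3. A single equivalent of NBS (THF, −78 °C) would then brominate C3 to give 15.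

3. Step 5. Activation of the hindered carbonyl by the phosphite dibromide may be incomplete, or liberated HBr may add across the new bromoalkene and bromine may attack the pyrrole ring. The fallback sets out from 9 and comes back at 10, and exchanges oxyphosphonium activation for hydrazone oxidation. Ketone 9 would be condensed with 1,2-bis(tert-butyldimethylsilyl)hydrazine under Sc(OTf)3 catalysis to give the N-(tert-butyldimethylsilyl)hydrazone of 9, F4. Slow addition of F4 to Br2 and 2-tert-butyl-1,1,3,3-tetramethylguanidine in CH2Cl2 at 0 °C (Barton vinyl halide synthesis in its N-silylhydrazone form: diazoalkane, bromodiazonium ion, loss of N2 and of a methyl proton) should give 10.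

**Further compounds**
F0 | step 6 | none | none
F1 | step 8 | 3,3,4,6-tetrabromoindolin-2-one | O=C1Nc2cc(Br)cc(Br)c2C1(Br)Br
F2 | step 8 | 4,6-dibromoindolin-2-one | O=C1Cc2c(Br)cc(Br)cc2N1
F3 | step 8 | 2,4,6-tribromo-1H-indole | Brc1cc(Br)c2cc(Br)[nH]c2c1
F4 | step 5 | 1-[2-(2,2-dibromoethenyl)-1-(phenylsulfonyl)-1H-pyrrol-3-yl]ethan-1-one N-(tert-butyldimethylsilyl)hydrazone (C=N geometry not controlled) | CC(=NN[Si](C)(C)C(C)(C)C)c1ccn(S(=O)(=O)c2ccccc2)c1C=C(Br)Br
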